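**Plan**

1. Retrosynthesis: four benzyl ethers and a helper chlorine on C5 of ring A come off last. The upper pyran ring is then cut at O1–C8a and C4a–C4 together, which removes ring A as an aryne and leaves the trans-2,3-diaryloxetane 37 (O1–C2–C3–C4 of the chroman). The oxetane C3–C4 bond is cut to imide 26 and aldehyde 19. In 19 the lower chroman is cut at O1''–C8a'' (aryl ether) and C3''–C4'' (enolate alkylation).
2. Enabling feature: C4 of the upper chroman is benzylic to ring D (the tetrasubstituted ring that also carries the lower chroman), para to that ring's C4 oxygen and ortho to its methoxy group, and O1 and C4 are 1,3-related across C2–C3. O1–C2–C3–C4 can therefore be stored as a strained oxetane whose C4–O bond ionises once the oxygen is arylated, so ring A can enter between O1 and C4 as an aryne.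
3. Forward order: ring D is differentiated (formyl, benzyloxy, methoxy); the lower chroman is built on it (Evans alkylation, then palladium-catalysed aryl ether closure); the oxetane is built on the aldehyde (anti-aldol, reduction, 4-exo-tet closure); ring A is inserted; hydrogenolysis ends the route.
4. Stereochemistry: both C3 centres come from (4R)-4-benzyl-1,3-oxazolidin-2-one (chelate-controlled alkylation and aldol on the same enolate face). C4 is set in the key step by the C3 centre (trans). The aldol carbinol centre, which is C2 of the oxetane, is lost in the cation on purpose.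
5. The chlorine next to the aryne bond (future C5 of ring A) fixes the direction of aryne capture and is removed with the benzyl groups.

Key step: step 24

Assumption: in the MgCl2-catalysed aldol of step 21 the chelated (Z)-enolate of the oxazolidinone imide is taken to react on the face opposite the auxiliary benzyl group, the same face as in the alkylation of step 10.

**Route**

Step 1
Reactants: 1 2-bromo-4-hydroxybenzaldehyde
Product: 2 4-(benzyloxy)-2-bromobenzaldehyde
Conditions: BnBr, K2CO3, DMF, rt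
Reagents that add atoms: benzyl bromide BrCc1ccccc1
Why: Williamson ether synthesis, in which the phenoxide is benzylated on oxygen while the aldehyde and the aryl bromide are inert.

Step 2
Reactants: 2 4-(benzyloxy)-2-bromobenzaldehyde
Product: 3 [4-(benzyloxy)-2-bromophenyl]methanol
Conditions: NaBH4, MeOH, 0 °C
Reagents that add atoms: none
Why: Borohydride reduction of an aryl aldehyde to the benzyl alcohol, which leaves the aryl bromide and the benzyl ether untouched.

Step 3
Reactants: 3 [4-(benzyloxy)-2-bromophenyl]methanol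
Product: 4 4-(benzyloxy)-2-bromo-1-(bromomethyl)benzene
Conditions: PBr3, CH2Cl2, 0 °C
Reagents that add atoms: phosphorus tribromide BrP(Br)Br
Why: Conversion of a benzylic alcohol into the bromide with PBr3 (displacement on the alkoxyphosphorus intermediate) gives the alkylating agent for step 10.

Step 4
Reactants: 5 methyl 2-(3,5-dihydroxyphenyl)acetate
Product: 7 methyl 2-(2-formyl-3,5-dihydroxyphenyl)acetate, via aryl iminium chloride 6 (not isolated)
Conditions: POCl3, DMF, MeCN, 0 °C to rt; then H2O, 60 °C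
Reagents that add atoms: N,N-dimethylformamide CN(C)C=O; water O
Why: Vilsmeier–Haack formylation, in which the chloroiminium ion attacks the resorcinol ring at the carbon para to one hydroxyl and ortho to the other, next to the side chain (the orcinol pattern), and hydrolysis of iminium salt 6 gives the aldehyde.

Step 5
Reactants: 7 methyl 2-(2-formyl-3,5-dihydroxyphenyl)acetate
Product: 8 methyl 2-[5-(benzyloxy)-2-formyl-3-hydroxyphenyl]acetate
Conditions: BnBr (1.0 equiv), KHCO3, DMF, 40 °C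
Reagents that add atoms: benzyl bromide BrCc1ccccc1
Why: Williamson etherification under mild base should be selective for the hydroxyl para to the formyl group, the more acidic one, because the ortho hydroxyl is held in a hydrogen bond to the aldehyde.

Step 6
Reactants: 8 methyl 2-[5-(benzyloxy)-2-formyl-3-hydroxyphenyl]acetate
Product: 9 methyl 2-[5-(benzyloxy)-2-formyl-3-methoxyphenyl]acetate
Conditions: MeI, K2CO3, DMF, rt
Reagents that add atoms: iodomethane CI
Why: Williamson methylation of the remaining chelated phenol fixes the methoxy/benzyloxy pattern of ring D.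

Step 7
Reactants: 9 methyl 2-[5-(benzyloxy)-2-formyl-3-methoxyphenyl]acetate
Product: 10 methyl 2-[5-(benzyloxy)-2-(1,3-dioxolan-2-yl)-3-methoxyphenyl]acetate
Conditions: Me3SiOCH2CH2OSiMe3, Me3SiOTf (cat.), CH2Cl2, −78 to −20 °C
Reagents that add atoms: 1,2-bis(trimethylsilyloxy)ethane C[Si](C)(C)OCCO[Si](C)(C)C
Why: Acetal formation under silyl triflate catalysis (Noyori acetalisation) masks the aldehyde as a dioxolane without transesterifying the methyl ester, so that enolate chemistry can follow.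

Step 8
Reactants: 10 methyl 2-[5-(benzyloxy)-2-(1,3-dioxolan-2-yl)-3-methoxyphenyl]acetate
Product: 11 2-[5-(benzyloxy)-2-(1,3-dioxolan-2-yl)-3-methoxyphenyl]acetic acid
Conditions: LiOH, THF/H2O, rt; then 1 M HCl to pH 5, 0 °C
Reagents that add atoms: lithium hydroxide [Li+].[OH-]
Why: Ester saponification with hydroxide, where cold acidification only to pH 5 should keep the acid-labile aryl dioxolane.

Step 9
Reactants: 11 2-[5-(benzyloxy)-2-(1,3-dioxolan-2-yl)-3-methoxyphenyl]acetic acid; 12 (4R)-4-benzyl-1,3-oxazolidin-2-one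
Product: 14 (4R)-4-benzyl-3-{2-[5-(benzyloxy)-2-(1,3-dioxolan-2-yl)-3-methoxyphenyl]acetyl}-1,3-oxazolidin-2-one, via mixed pivalic anhydride 13 (not isolated)
Conditions: t-BuCOCl, Et3N, THF, −20 °C; then 12, LiCl, −20 °C to rt
Reagents that add atoms: none
Why: N-Acylation of the oxazolidinone through mixed anhydride 13, which is attacked at the less hindered arylacetyl carbonyl, installs the Evans auxiliary.

Step 10
Reactants: 14 (4R)-4-benzyl-3-{2-[5-(benzyloxy)-2-(1,3-dioxolan-2-yl)-3-methoxyphenyl]acetyl}-1,3-oxazolidin-2-one; 4 4-(benzyloxy)-2-bromo-1-(bromomethyl)benzene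
Product: 16 (4R)-4-benzyl-3-{(2R)-3-[4-(benzyloxy)-2-bromophenyl]-2-[5-(benzyloxy)-2-(1,3-dioxolan-2-yl)-3-methoxyphenyl]propanoyl}-1,3-oxazolidin-2-one, via sodium (Z)-enolate 15 (not isolated)
Conditions: NaN(SiMe3)2, THF, −78 °C; then 4, −78 to −40 °C
Reagents that add atoms: none
Why: Evans asymmetric alkylation, in which the chelated sodium (Z)-enolate 15 is alkylated by the benzylic bromide on the face opposite the C4 benzyl group of the auxiliary, setting the (R) centre that becomes C3 of the lower chroman.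

Step 11
Reactants: 16 (4R)-4-benzyl-3-{(2R)-3-[4-(benzyloxy)-2-bromophenyl]-2-[5-(benzyloxy)-2-(1,3-dioxolan-2-yl)-3-methoxyphenyl]propanoyl}-1,3-oxazolidin-2-one
Product: 17 (2R)-3-[4-(benzyloxy)-2-bromophenyl]-2-[5-(benzyloxy)-2-(1,3-dioxolan-2-yl)-3-methoxyphenyl]propan-1-ol
Conditions: LiBH4, MeOH (1.5 equiv), THF, 0 °C
Reagents that add atoms: none
Why: Reductive cleavage of the N-acyloxazolidinone with LiBH4 should give the primary alcohol without touching the α-aryl stereocentre, the acetal or the aryl bromide.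

Step 12
Reactants: 17 (2R)-3-[4-(benzyloxy)-2-bromophenyl]-2-[5-(benzyloxy)-2-(1,3-dioxolan-2-yl)-3-methoxyphenyl]propan-1-ol
Product: 18 (3R)-7-(benzyloxy)-3-[5-(benzyloxy)-2-(1,3-dioxolan-2-yl)-3-methoxyphenyl]-3,4-dihydro-2H-chromene
Conditions: Pd(OAc)2 (3 mol%), 2-(di-tert-butylphosphino)-1,1'-binaphthyl (4 mol%), Cs2CO3, toluene, 70 °C
Reagents that add atoms: none
Why: Intramolecular palladium-catalysed C–O coupling (Buchwald–Hartwig etherification) of the primary alcohol with the ortho aryl bromide closes the lower pyran ring at atoms remote from the stereocentre.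

Step 13
Reactants: 18 (3R)-7-(benzyloxy)-3-[5-(benzyloxy)-2-(1,3-dioxolan-2-yl)-3-methoxyphenyl]-3,4-dihydro-2H-chromene
Product: 19 4-(benzyloxy)-2-[(3R)-7-(benzyloxy)-3,4-dihydro-2H-chromen-3-yl]-6-methoxybenzaldehyde
Conditions: pyridinium p-toluenesulfonate (cat.), acetone/H2O, 50 °C
Reagents that add atoms: water O
Why: Mild acid-catalysed acetal hydrolysis returns the aldehyde, the electron-rich ring making the dioxolane labile enough for pyridinium catalysis.

Step 14
Reactants: 20 2-hydroxy-4,5-dimethoxybenzaldehyde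
Product: 21 2-(benzyloxy)-4,5-dimethoxybenzaldehyde
Conditions: BnBr, K2CO3, DMF, 50 °C
Reagents that add atoms: benzyl bromide BrCc1ccccc1
Why: Williamson benzylation of the phenol protects the future ring B hydroxyl as a hydrogenolysable ether.

Step 15
Reactants: 21 2-(benzyloxy)-4,5-dimethoxybenzaldehyde
Product: 23 2-[2-(benzyloxy)-4,5-dimethoxyphenyl]acetonitrile, via N-(1-tosylvinyl)formamide 22 (not isolated)
Conditions: TosMIC, KOt-Bu, DME, −30 °C to rt; then MeOH, reflux
Reagents that add atoms: p-toluenesulfonylmethyl isocyanide Cc1ccc(cc1)S(=O)(=O)C[N+]#[C-]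
Why: van Leusen reductive cyanation, in which TosMIC adds to the aldehyde, oxazoline formation and ring opening give formamide 22, and methanolysis with loss of sulfinate delivers the one-carbon homologated nitrile.

Step 16
Reactants: 23 2-[2-(benzyloxy)-4,5-dimethoxyphenyl]acetonitrile
Product: 24 2-[2-(benzyloxy)-4,5-dimethoxyphenyl]acetic acid
Conditions: NaOH, EtOH/H2O, reflux; then HCl
Reagents that add atoms: sodium hydroxide [Na+].[OH-]; water O
Why: Basic nitrile hydrolysis gives the arylacetic acid, the benzyl and methyl ethers being stable to hydroxide.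

Step 17
Reactants: 24 2-[2-(benzyloxy)-4,5-dimethoxyphenyl]acetic acid; 12 (4R)-4-benzyl-1,3-oxazolidin-2-one
Product: 26 (4R)-4-benzyl-3-{2-[2-(benzyloxy)-4,5-dimethoxyphenyl]acetyl}-1,3-oxazolidin-2-one, via mixed pivalic anhydride 25 (not isolated)
Conditions: t-BuCOCl, Et3N, THF, −20 °C; then 12, LiCl, −20 °C to rt
Reagents that add atoms: none
Why: N-Acylation of the oxazolidinone through the mixed pivalic anhydride, as in step 9.

Step 18
Reactants: 27 4-(benzyloxy)phenol
Product: 28 4-(benzyloxy)-2-chlorophenol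
Conditions: SO2Cl2, (s-Bu)2NH (cat.), toluene, 0 °C to rt
Reagents that add atoms: sulfuryl chloride ClS(Cl)(=O)=O
Why: Electrophilic aromatic chlorination under secondary amine catalysis goes ortho to the free hydroxyl, the strongest director, since its para position is blocked.

Step 19
Reactants: 28 4-(benzyloxy)-2-chlorophenol
Product: 29 4-(benzyloxy)-2-bromo-6-chlorophenol
Conditions: N-bromosuccinimide, i-Pr2NH (cat.), CH2Cl2, 0 °C
Reagents that add atoms: N-bromosuccinimide BrN1C(=O)CCC1=O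
Why: Amine-catalysed ortho-bromination of the phenol takes the only remaining position ortho to the hydroxyl.

Step 20
Reactants: 29 4-(benzyloxy)-2-bromo-6-chlorophenol
Product: 32 4-(benzyloxy)-2-chloro-6-(trimethylsilyl)phenyl trifluoromethanesulfonate, via aryl trimethylsilyl ether 30 (not isolated), via lithium 2-silylphenolate 31 (not isolated)
Conditions: HN(SiMe3)2, THF, 70 °C, then evaporation; n-BuLi, THF, −100 to −78 °C; then Tf2O, −78 °C to rt
Reagents that add atoms: hexamethyldisilazane C[Si](C)(C)N[Si](C)(C)C; trifluoromethanesulfonic anhydride FC(F)(F)S(=O)(=O)OS(=O)(=O)C(F)(F)F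
Why: Standard preparation of an o-silylaryl triflate by O-silylation, bromine–lithium exchange with retro-Brook migration of silicon from oxygen to carbon, and triflation of phenolate 31, the chlorine not being exchanged at low temperature.

Step 21
Reactants: 26 (4R)-4-benzyl-3-{2-[2-(benzyloxy)-4,5-dimethoxyphenyl]acetyl}-1,3-oxazolidin-2-one; 19 4-(benzyloxy)-2-[(3R)-7-(benzyloxy)-3,4-dihydro-2H-chromen-3-yl]-6-methoxybenzaldehyde
Product: 33 (4R)-4-benzyl-3-[(2S,3R)-3-{4-(benzyloxy)-2-[(3R)-7-(benzyloxy)-3,4-dihydro-2H-chromen-3-yl]-6-methoxyphenyl}-2-[2-(benzyloxy)-4,5-dimethoxyphenyl]-3-[(trimethylsilyl)oxy]propanoyl]-1,3-oxazolidin-2-one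
Conditions: MgCl2 (0.2 equiv), Et3N, Me3SiCl, EtOAc, 23 °C
Reagents that add atoms: chlorotrimethylsilane C[Si](C)(C)Cl
Why: MgCl2-catalysed direct anti-aldol reaction of an N-acyloxazolidinone (soft enolisation, chelated (Z)-enolate attacked opposite the auxiliary benzyl group, aldolate trapped by silylation so that addition to the hindered electron-rich aldehyde is not reversed) sets the (2S) centre that becomes C3 of the upper chroman, the (3R) carbinol centre being disposable.

Step 22
Reactants: 33 (4R)-4-benzyl-3-[(2S,3R)-3-{4-(benzyloxy)-2-[(3R)-7-(benzyloxy)-3,4-dihydro-2H-chromen-3-yl]-6-methoxyphenyl}-2-[2-(benzyloxy)-4,5-dimethoxyphenyl]-3-[(trimethylsilyl)oxy]propanoyl]-1,3-oxazolidin-2-one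
Product: 35 (1R,2R)-1-{4-(benzyloxy)-2-[(3R)-7-(benzyloxy)-3,4-dihydro-2H-chromen-3-yl]-6-methoxyphenyl}-2-[2-(benzyloxy)-4,5-dimethoxyphenyl]propane-1,3-diol, via silyl ether alcohol 34 (not isolated)
Conditions: LiBH4, MeOH (2 equiv), THF, 0 °C; then K2CO3, MeOH, rt
Reagents that add atoms: none
Why: LiBH4 reductive removal of the auxiliary followed by carbonate-catalysed methanolysis of the trimethylsilyl ether should give the anti 1,3-diol with both centres intact.

Step 23
Reactants: 35 (1R,2R)-1-{4-(benzyloxy)-2-[(3R)-7-(benzyloxy)-3,4-dihydro-2H-chromen-3-yl]-6-methoxyphenyl}-2-[2-(benzyloxy)-4,5-dimethoxyphenyl]propane-1,3-diol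
Product: 37 (2R,3R)-2-{4-(benzyloxy)-2-[(3R)-7-(benzyloxy)-3,4-dihydro-2H-chromen-3-yl]-6-methoxyphenyl}-3-[2-(benzyloxy)-4,5-dimethoxyphenyl]oxetane, via primary tosylate 36 (not isolated)
Conditions: n-BuLi (1.0 equiv), THF, −78 to 0 °C; TsCl (1.0 equiv), 0 °C; then n-BuLi (1.05 equiv), 0 to 45 °C
Reagents that add atoms: none
Why: Intramolecular Williamson etherification, in which the primary hydroxyl is sulfonylated selectively and the benzylic alkoxide closes the oxetane by 4-exo-tet displacement with retention at both stereocentres, the anti diol giving the less hindered trans-oxetane.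

Step 24
Reactants: 37 (2R,3R)-2-{4-(benzyloxy)-2-[(3R)-7-(benzyloxy)-3,4-dihydro-2H-chromen-3-yl]-6-methoxyphenyl}-3-[2-(benzyloxy)-4,5-dimethoxyphenyl]oxetane; 32 4-(benzyloxy)-2-chloro-6-(trimethylsilyl)phenyl trifluoromethanesulfonate
Product: 41 (3R,4R)-7-(benzyloxy)-4-{4-(benzyloxy)-2-[(3R)-7-(benzyloxy)-3,4-dihydro-2H-chromen-3-yl]-6-methoxyphenyl}-3-[2-(benzyloxy)-4,5-dimethoxyphenyl]-5-chloro-3,4-dihydro-2H-chromene, via 5-(benzyloxy)-3-chlorobenzyne 38 (not isolated), via O-aryloxetanium aryl anion zwitterion 39 (not isolated), via benzylic cation aryl anion zwitterion 40 (not isolated)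
Conditions: CsF (3 equiv), MeCN/toluene (1:3), 40 °C, slow addition of 32 (1.5 equiv)
Reagents that add atoms: none
Why: Proposed new method: fluoride unmasks aryne 38 from 32, the oxetane oxygen of 37 adds to the aryne carbon remote from chlorine to give zwitterion 39, and the strained ring then ionises at the C2–O bond (that carbon is benzylic to ring D and para/ortho to its two ether oxygens) to the p-alkoxybenzyl cation/aryl anion pair 40, which collapses by C–C bond formation. The closest known reaction types are the insertion of arynes into the benzylic C–O bond of styrene oxide to give dihydrobenzofurans and the ring-opening three-component couplings of cyclic ethers with arynes, and the unprecedented part is formal insertion into an oxetane C–O bond with ring expansion to a chroman, driven by release of the oxetane strain. The upper pyran ring closes by ion-pair recombination of the aryl anion carbon (future C4a) with the planar cationic carbon (future C4) through a six-membered chair-like array, formally a 6-exo-trig addition to the quinone-methide-like cation. The only new stereocentre, C4, should be set by the existing C3 centre, ring B lying pseudo-equatorial and ring D taking the opposite face to give the trans product (named 4R here only because chlorine raises the rank of C4a; the spatial arrangement is that of the target), and since the oxetane C2 configuration is erased in 40 both oxetane diastereomers would converge. The step needs regioselective aryne capture (oxygen meta to the benzyloxy group) and cleavage of the correct oxetane C–O bond: the first is secured by the chlorine next to the aryne bond, whose inductive effect and ring distortion send the nucleophile to the remote carbon and place the anion beside chlorine, the second by the cation-stabilising ring D.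

Step 25
Reactants: 41 (3R,4R)-7-(benzyloxy)-4-{4-(benzyloxy)-2-[(3R)-7-(benzyloxy)-3,4-dihydro-2H-chromen-3-yl]-6-methoxyphenyl}-3-[2-(benzyloxy)-4,5-dimethoxyphenyl]-5-chloro-3,4-dihydro-2H-chromene
Product: 42 (3R,4S)-4-{4-hydroxy-2-[(3R)-7-hydroxy-3,4-dihydro-2H-chromen-3-yl]-6-methoxyphenyl}-3-(2-hydroxy-4,5-dimethoxyphenyl)-3,4-dihydro-2H-chromen-7-ol
Conditions: H2 (1 atm), 10% Pd/C, Et3N, THF/MeOH, rt
Reagents that add atoms: none
Why: Heterogeneous palladium-catalysed hydrogenolysis should remove the four benzyl ethers and, with triethylamine present, the aryl chloride, leaving the three stereocentres and the methyl ethers untouched.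

**Compound list**

1 | 2-bromo-4-hydroxybenzaldehyde | O=Cc1ccc(O)cc1Br | starting material
2 | 4-(benzyloxy)-2-bromobenzaldehyde | O=Cc1ccc(OCc2ccccc2)cc1Br | intermediate
3 | [4-(benzyloxy)-2-bromophenyl]methanol | OCc1ccc(OCc2ccccc2)cc1Br | intermediate
4 | 4-(benzyloxy)-2-bromo-1-(bromomethyl)benzene | BrCc1ccc(OCc2ccccc2)cc1Br | intermediate
5 | methyl 2-(3,5-dihydroxyphenyl)acetate | COC(=O)Cc1cc(O)cc(O)c1 | starting material
6 | N-{[2,4-dihydroxy-6-(2-methoxy-2-oxoethyl)phenyl]methylidene}-N-methylmethanaminium chloride (not isolated) | COC(=O)Cc1cc(O)cc(O)c1C=[N+](C)C.[Cl-] | intermediate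
7 | methyl 2-(2-formyl-3,5-dihydroxyphenyl)acetate | COC(=O)Cc1cc(O)cc(O)c1C=O | intermediate
8 | methyl 2-[5-(benzyloxy)-2-formyl-3-hydroxyphenyl]acetate | COC(=O)Cc1cc(OCc2ccccc2)cc(O)c1C=O | intermediate
9 | methyl 2-[5-(benzyloxy)-2-formyl-3-methoxyphenyl]acetate | COC(=O)Cc1cc(OCc2ccccc2)cc(OC)c1C=O | intermediate
10 | methyl 2-[5-(benzyloxy)-2-(1,3-dioxolan-2-yl)-3-methoxyphenyl]acetate | COC(=O)Cc1cc(OCc2ccccc2)cc(OC)c1C1OCCO1 | intermediate
11 | 2-[5-(benzyloxy)-2-(1,3-dioxolan-2-yl)-3-methoxyphenyl]acetic acid | OC(=O)Cc1cc(OCc2ccccc2)cc(OC)c1C1OCCO1 | intermediate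
12 | (4R)-4-benzyl-1,3-oxazolidin-2-one | O=C1N[C@H](Cc2ccccc2)CO1 | starting material
13 | 2-[5-(benzyloxy)-2-(1,3-dioxolan-2-yl)-3-methoxyphenyl]acetic 2,2-dimethylpropanoic anhydride (not isolated) | CC(C)(C)C(=O)OC(=O)Cc1cc(OCc2ccccc2)cc(OC)c1C1OCCO1 | intermediate
14 | (4R)-4-benzyl-3-{2-[5-(benzyloxy)-2-(1,3-dioxolan-2-yl)-3-methoxyphenyl]acetyl}-1,3-oxazolidin-2-one | O=C(Cc1cc(OCc2ccccc2)cc(OC)c1C1OCCO1)N1[C@H](Cc2ccccc2)COC1=O | intermediate
15 | sodium (Z)-enolate of 14 (not isolated) | [Na+].[O-]/C(=C\c1cc(OCc2ccccc2)cc(OC)c1C1OCCO1)N1[C@H](Cc2ccccc2)COC1=O | intermediate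
16 | (4R)-4-benzyl-3-{(2R)-3-[4-(benzyloxy)-2-bromophenyl]-2-[5-(benzyloxy)-2-(1,3-dioxolan-2-yl)-3-methoxyphenyl]propanoyl}-1,3-oxazolidin-2-one | O=C([C@H](Cc3ccc(OCc4ccccc4)cc3Br)c1cc(OCc2ccccc2)cc(OC)c1C1OCCO1)N1[C@H](Cc2ccccc2)COC1=O | intermediate
17 | (2R)-3-[4-(benzyloxy)-2-bromophenyl]-2-[5-(benzyloxy)-2-(1,3-dioxolan-2-yl)-3-methoxyphenyl]propan-1-ol | OC[C@H](Cc3ccc(OCc4ccccc4)cc3Br)c1cc(OCc2ccccc2)cc(OC)c1C1OCCO1 | intermediate
18 | (3R)-7-(benzyloxy)-3-[5-(benzyloxy)-2-(1,3-dioxolan-2-yl)-3-methoxyphenyl]-3,4-dihydro-2H-chromene | O1CCOC1c1c(OC)cc(OCc2ccccc2)cc1[C@@H]3COc4cc(OCc5ccccc5)ccc4C3 | intermediate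
19 | 4-(benzyloxy)-2-[(3R)-7-(benzyloxy)-3,4-dihydro-2H-chromen-3-yl]-6-methoxybenzaldehyde | O=Cc1c(OC)cc(OCc2ccccc2)cc1[C@@H]3COc4cc(OCc5ccccc5)ccc4C3 | intermediate
20 | 2-hydroxy-4,5-dimethoxybenzaldehyde | O=Cc1cc(OC)c(OC)cc1O | starting material
21 | 2-(benzyloxy)-4,5-dimethoxybenzaldehyde | O=Cc1cc(OC)c(OC)cc1OCc1ccccc1 | intermediate
22 | N-{2-[2-(benzyloxy)-4,5-dimethoxyphenyl]-1-(4-methylbenzenesulfonyl)ethenyl}formamide (not isolated) | O=CNC(=Cc1cc(OC)c(OC)cc1OCc1ccccc1)S(=O)(=O)c1ccc(C)cc1 | intermediate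
23 | 2-[2-(benzyloxy)-4,5-dimethoxyphenyl]acetonitrile | N#CCc1cc(OC)c(OC)cc1OCc1ccccc1 | intermediate
24 | 2-[2-(benzyloxy)-4,5-dimethoxyphenyl]acetic acid | OC(=O)Cc1cc(OC)c(OC)cc1OCc1ccccc1 | intermediate
25 | 2-[2-(benzyloxy)-4,5-dimethoxyphenyl]acetic 2,2-dimethylpropanoic anhydride (not isolated) | CC(C)(C)C(=O)OC(=O)Cc1cc(OC)c(OC)cc1OCc1ccccc1 | intermediate
26 | (4R)-4-benzyl-3-{2-[2-(benzyloxy)-4,5-dimethoxyphenyl]acetyl}-1,3-oxazolidin-2-one | O=C(Cc1cc(OC)c(OC)cc1OCc1ccccc1)N1[C@H](Cc2ccccc2)COC1=O | intermediate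
27 | 4-(benzyloxy)phenol | Oc1ccc(OCc2ccccc2)cc1 | starting material
28 | 4-(benzyloxy)-2-chlorophenol | Oc1ccc(OCc2ccccc2)cc1Cl | intermediate
29 | 4-(benzyloxy)-2-bromo-6-chlorophenol | Oc1c(Cl)cc(OCc2ccccc2)cc1Br | intermediate
30 | [4-(benzyloxy)-2-bromo-6-chlorophenoxy]trimethylsilane (not isolated) | C[Si](C)(C)Oc1c(Cl)cc(OCc2ccccc2)cc1Br | intermediate
31 | lithium 4-(benzyloxy)-2-chloro-6-(trimethylsilyl)phenolate (not isolated) | [Li+].[O-]c1c(Cl)cc(OCc2ccccc2)cc1[Si](C)(C)C | intermediate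
32 | 4-(benzyloxy)-2-chloro-6-(trimethylsilyl)phenyl trifluoromethanesulfonate | FC(F)(F)S(=O)(=O)Oc1c(Cl)cc(OCc2ccccc2)cc1[Si](C)(C)C | intermediate
33 | (4R)-4-benzyl-3-[(2S,3R)-3-{4-(benzyloxy)-2-[(3R)-7-(benzyloxy)-3,4-dihydro-2H-chromen-3-yl]-6-methoxyphenyl}-2-[2-(benzyloxy)-4,5-dimethoxyphenyl]-3-[(trimethylsilyl)oxy]propanoyl]-1,3-oxazolidin-2-one | O=C([C@H]([C@@H](O[Si](C)(C)C)c1c(OC)cc(OCc2ccccc2)cc1[C@@H]3COc4cc(OCc5ccccc5)ccc4C3)c6cc(OC)c(OC)cc6OCc7ccccc7)N8[C@H](Cc9ccccc9)COC8=O | intermediate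
34 | (2R,3R)-3-{4-(benzyloxy)-2-[(3R)-7-(benzyloxy)-3,4-dihydro-2H-chromen-3-yl]-6-methoxyphenyl}-2-[2-(benzyloxy)-4,5-dimethoxyphenyl]-3-[(trimethylsilyl)oxy]propan-1-ol (not isolated) | OC[C@H]([C@@H](O[Si](C)(C)C)c1c(OC)cc(OCc2ccccc2)cc1[C@@H]3COc4cc(OCc5ccccc5)ccc4C3)c6cc(OC)c(OC)cc6OCc7ccccc7 | intermediate
35 | (1R,2R)-1-{4-(benzyloxy)-2-[(3R)-7-(benzyloxy)-3,4-dihydro-2H-chromen-3-yl]-6-methoxyphenyl}-2-[2-(benzyloxy)-4,5-dimethoxyphenyl]propane-1,3-diol | OC[C@H]([C@@H](O)c1c(OC)cc(OCc2ccccc2)cc1[C@@H]3COc4cc(OCc5ccccc5)ccc4C3)c6cc(OC)c(OC)cc6OCc7ccccc7 | intermediate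
36 | (2R,3R)-3-{4-(benzyloxy)-2-[(3R)-7-(benzyloxy)-3,4-dihydro-2H-chromen-3-yl]-6-methoxyphenyl}-2-[2-(benzyloxy)-4,5-dimethoxyphenyl]-3-hydroxypropyl 4-methylbenzenesulfonate (not isolated) | Cc8ccc(cc8)S(=O)(=O)OC[C@H]([C@@H](O)c1c(OC)cc(OCc2ccccc2)cc1[C@@H]3COc4cc(OCc5ccccc5)ccc4C3)c6cc(OC)c(OC)cc6OCc7ccccc7 | intermediate
37 | (2R,3R)-2-{4-(benzyloxy)-2-[(3R)-7-(benzyloxy)-3,4-dihydro-2H-chromen-3-yl]-6-methoxyphenyl}-3-[2-(benzyloxy)-4,5-dimethoxyphenyl]oxetane (trans) | C1[C@H]([C@@H](O1)c2c(OC)cc(OCc3ccccc3)cc2[C@@H]4COc5cc(OCc6ccccc6)ccc5C4)c7cc(OC)c(OC)cc7OCc8ccccc8 | intermediate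
38 | 5-(benzyloxy)-3-chlorobenzyne (5-(benzyloxy)-3-chloro-1,2-didehydrobenzene, not isolated) | ClC1=CC(OCc2ccccc2)=CC#C1 | intermediate
39 | O-aryloxetanium zwitterion: oxetane 37 arylated on oxygen by C1 of the aryne, carbanion on the ring carbon between the oxonium oxygen and chlorine (not isolated) | C1[C@H]([C@@H]([O+]1c1cc(OCc2ccccc2)cc(Cl)[c-]1)c2c(OC)cc(OCc3ccccc3)cc2[C@@H]4COc5cc(OCc6ccccc6)ccc5C4)c7cc(OC)c(OC)cc7OCc8ccccc8 | intermediate
40 | ring-opened zwitterion: aryl ether of the primary oxygen, benzylic cation at the ring D carbon, aryl anion ortho to the ether oxygen (not isolated) | [c-]1c(Cl)cc(OCc2ccccc2)cc1OC[C@H]([CH+]c2c(OC)cc(OCc3ccccc3)cc2[C@@H]4COc5cc(OCc6ccccc6)ccc5C4)c7cc(OC)c(OC)cc7OCc8ccccc8 | intermediate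
41 | (3R,4R)-7-(benzyloxy)-4-{4-(benzyloxy)-2-[(3R)-7-(benzyloxy)-3,4-dihydro-2H-chromen-3-yl]-6-methoxyphenyl}-3-[2-(benzyloxy)-4,5-dimethoxyphenyl]-5-chloro-3,4-dihydro-2H-chromene | COc1cc(OCc2ccccc2)c(cc1OC)[C@@H]3COc4cc(OCc5ccccc5)cc(Cl)c4[C@H]3c6c(OC)cc(OCc7ccccc7)cc6[C@@H]8COc9cc(OCc2ccccc2)ccc9C8 | intermediate
42 | (3R,4S)-4-{4-hydroxy-2-[(3R)-7-hydroxy-3,4-dihydro-2H-chromen-3-yl]-6-methoxyphenyl}-3-(2-hydroxy-4,5-dimethoxyphenyl)-3,4-dihydro-2H-chromen-7-ol | COc1cc(O)c([C@@H]2COc3cc(O)ccc3[C@H]2c2c(OC)cc(O)cc2[C@@H]2COc3cc(O)ccc3C2)cc1OC | target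

**Step count and risks**

Total step count: 25. Longest linear sequence: 15 steps (steps 4 to 13, then 21 to 25, from 5 to 42).

Steps most likely to fail:

1. Step 24 (proposed new method). The ortho-chloroaryl anion may lose chloride, or be protonated by the medium, before it reaches the cation. The cation may instead lose the C3 proton to give an allyl aryl ether. Facial selectivity at C4 may be poor under the peri strain from chlorine. The fallback uses only known reactions and no aryne. It sets out from diol 35: Mitsunobu etherification of the primary hydroxyl with 3-(benzyloxy)phenol (PPh3, diisopropyl azodicarboxylate, THF, 0 °C) should give the aryl ether (1R,2R)-3-[3-(benzyloxy)phenoxy]-1-{ring D}-2-{ring B}propan-1-ol F1. BF3·OEt2 in CH2Cl2 at −40 °C then ionises the benzylic alcohol, and intramolecular Friedel–Crafts alkylation para to the benzyloxy group should close the pyran ring trans to give the chlorine-free tetrabenzyl ether F2. Hydrogenolysis (H2, 10% Pd/C) returns to the route at target 42.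

2. Step 21. Addition of the enolate to the hindered, electron-rich aldehyde may be too slow, so that silylation of the enolate or reversal of the aldol takes over. The fallback makes the electrophile a cation instead of a carbonyl group. It sets out from 19 and 26: 19 is converted into its dimethyl acetal F3 (HC(OMe)3, MeOH, pyridinium p-toluenesulfonate). The titanium enolate of 26 (TiCl4, i-Pr2NEt, CH2Cl2, −78 °C) adds to the oxocarbenium ion from F3 on the same enolate face to give the β-methoxy imide F4, whose methoxy-bearing centre need not be controlled. LiBH4 gives the alcohol F5. Mitsunobu etherification with 3-(benzyloxy)phenol gives the aryl ether F6. BF3·OEt2 ionises the benzylic methyl ether and Friedel–Crafts closure gives the tetrabenzyl ether F2, which is hydrogenolysed to rejoin the route at 42.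

3. Step 23. The γ-tosyloxy alkoxide may fragment (Grob-type) to aldehyde 19 and a styrene instead of closing the four-membered ring, or the wrong hydroxyl may be sulfonylated. The fallback avoids the oxetane and forms the two bonds one after the other. It sets out from 35: aryne 38 (from 32, CsF, MeCN, rt) inserts into the primary O–H bond, a known aryl ether synthesis, with oxygen again going to the carbon remote from chlorine, to give the 3-(benzyloxy)-5-chlorophenyl ether F7. BF3·OEt2 in CH2Cl2 at −40 °C then closes the ring by Friedel–Crafts alkylation at the carbon between the ether oxygen and chlorine (para to the benzyloxy group), and the route is rejoined at 41.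

Further compounds

F1 | step 24 | (1R,2R)-3-[3-(benzyloxy)phenoxy]-1-{4-(benzyloxy)-2-[(3R)-7-(benzyloxy)-3,4-dihydro-2H-chromen-3-yl]-6-methoxyphenyl}-2-[2-(benzyloxy)-4,5-dimethoxyphenyl]propan-1-ol | C(c8ccccc8)Oc9cccc(c9)OC[C@H]([C@@H](O)c1c(OC)cc(OCc2ccccc2)cc1[C@@H]3COc4cc(OCc5ccccc5)ccc4C3)c6cc(OC)c(OC)cc6OCc7ccccc7
F2 | step 24 | (3R,4S)-7-(benzyloxy)-4-{4-(benzyloxy)-2-[(3R)-7-(benzyloxy)-3,4-dihydro-2H-chromen-3-yl]-6-methoxyphenyl}-3-[2-(benzyloxy)-4,5-dimethoxyphenyl]-3,4-dihydro-2H-chromene | COc1cc(OCc2ccccc2)c(cc1OC)[C@@H]3COc4cc(OCc5ccccc5)ccc4[C@H]3c6c(OC)cc(OCc7ccccc7)cc6[C@@H]8COc9cc(OCc2ccccc2)ccc9C8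
F3 | step 21 | (3R)-7-(benzyloxy)-3-[5-(benzyloxy)-2-(dimethoxymethyl)-3-methoxyphenyl]-3,4-dihydro-2H-chromene | COC(OC)c1c(OC)cc(OCc2ccccc2)cc1[C@@H]3COc4cc(OCc5ccccc5)ccc4C3
F4 | step 21 | (4R)-4-benzyl-3-[(2S)-3-{4-(benzyloxy)-2-[(3R)-7-(benzyloxy)-3,4-dihydro-2H-chromen-3-yl]-6-methoxyphenyl}-2-[2-(benzyloxy)-4,5-dimethoxyphenyl]-3-methoxypropanoyl]-1,3-oxazolidin-2-one (methoxy-bearing centre not controlled) | O=C([C@H](C(OC)c1c(OC)cc(OCc2ccccc2)cc1[C@@H]3COc4cc(OCc5ccccc5)ccc4C3)c6cc(OC)c(OC)cc6OCc7ccccc7)N8[C@H](Cc9ccccc9)COC8=O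
F5 | step 21 | (2R)-3-{4-(benzyloxy)-2-[(3R)-7-(benzyloxy)-3,4-dihydro-2H-chromen-3-yl]-6-methoxyphenyl}-2-[2-(benzyloxy)-4,5-dimethoxyphenyl]-3-methoxypropan-1-ol | OC[C@H](C(OC)c1c(OC)cc(OCc2ccccc2)cc1[C@@H]3COc4cc(OCc5ccccc5)ccc4C3)c6cc(OC)c(OC)cc6OCc7ccccc7
F6 | step 21 | 1-(benzyloxy)-3-{[(2R)-3-{4-(benzyloxy)-2-[(3R)-7-(benzyloxy)-3,4-dihydro-2H-chromen-3-yl]-6-methoxyphenyl}-2-[2-(benzyloxy)-4,5-dimethoxyphenyl]-3-methoxypropyl]oxy}benzene | C(c8ccccc8)Oc9cccc(c9)OC[C@H](C(OC)c1c(OC)cc(OCc2ccccc2)cc1[C@@H]3COc4cc(OCc5ccccc5)ccc4C3)c6cc(OC)c(OC)cc6OCc7ccccc7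
F7 | step 23 | (1R,2R)-3-[3-(benzyloxy)-5-chlorophenoxy]-1-{4-(benzyloxy)-2-[(3R)-7-(benzyloxy)-3,4-dihydro-2H-chromen-3-yl]-6-methoxyphenyl}-2-[2-(benzyloxy)-4,5-dimethoxyphenyl]propan-1-ol | C(c8ccccc8)Oc9cc(Cl)cc(c9)OC[C@H]([C@@H](O)c1c(OC)cc(OCc2ccccc2)cc1[C@@H]3COc4cc(OCc5ccccc5)ccc4C3)c6cc(OC)c(OC)cc6OCc7ccccc7
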